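## Structural features

The target is a gibberellane-type C20 diterpenoid, numbered here as the gibberellins are. A cyclohexane (ring A: C1–C5, C10) and a cyclopentane (ring B: C5, C6, C8, C9, C10) share the C5–C10 bond. Ring B shares the C8–C9 bond with a bicyclo[3.2.1]octane (rings C and D: C8, C9, C11–C16), in which C14 is the one-carbon bridge and C15–C16 the two-carbon bridge. There are nine stereocentres, seven of them contiguous around ring B (C3, C4, C5, C6, C8, C9, C10). Three carbons (C4, C8, C10) are quaternary; C4 and C10 flank C5, with the carboxyl C19 and the methyl C20 cis and 1,3-diaxial across a trans A/B junction. The hydroxymethyl C7 on C6 is cis to H5, and the C16 carbinol has its methyl on the side of C14 and its hydroxyl on the side of C11/C12. The fragile points are the axial 3-hydroxyl β to the C19 carboxyl (retro-aldol under base, decarboxylation if C3 is a ketone while C19 is a free acid), the hindered C19 ester position, and the tertiary C16 alcohol, which ionises under strong acid. The real difficulty is the crowded sequence C4–C5–C10–C9–C8, in which two quaternary carbons must be joined through C5 and tied to the bicyclooctane with the correct sense at C9 and C6. Because rings A and B share C5 and C10, a radical on C4 that adds to C5 leaves a tertiary radical on C10 that can reach C9 of a C9=C11 alkene. One chain therefore forms C4–C5 and C9–C10, closes rings A and B onto a finished ring C/D unit and sets C4, C5, C9 and C10.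

## Logic of the disconnections

28 is traced back to 27 by restoring a C11=C12 alkene and a benzyl group on the C19 carboxyl. One neutral hydrogenation then finishes the molecule, and the β-hydroxy acid never meets base or a nucleophile. The gain is that the unsaturation left by the radical chain and the ester needed for it disappear together. The demand is that the alkene is saturated faster than it migrates toward C9.

27 is traced back through 26 to 25 by placing silyl groups on O7 and O16 and by cutting the C3–H bond to a ketone. The C3 carbonyl is what the radical step requires, and a keto ester without α-hydrogen cannot epimerise. The demand is hydride delivery to the equatorial face of C3, and reduction before the ester is cleaved, since a 3-oxo acid would lose CO2.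

25 is cut at C4–C5 and C9–C10 to give 24. This removes rings A and B, two of the three quaternary carbons and four stereocentres in one operation, and leaves an open chain attached to a small bicycle. The demand is a radical chain that closes ring A before ring B, attacks one face of C5 and of C9, and is not intercepted at C10 or by O16. The spectator groups of 24 are chosen accordingly: a silyl ether on O16, a robust silyl ether on O7, and a benzyl instead of a methyl ester.

24 is cut at C3–C4 to give 21 and 22. The cut separates the keto ester head from the chain at the only carbonyl–carbon bond that an ester enolate can make. The gain is a commercial three-carbon ester. The demand is selective acylation of the enolate of 22 by 21 without proton exchange.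

21 is cut at C1–C2, with the C5=C10 alkene moved back to C10=C1 and oxygen placed on C5, to give 18 and 19. A sigmatropic shift builds the trisubstituted alkene with E geometry and adds C2 and C3 in one step. The demand is a chair transition state with the C6 branch equatorial and survival of both silyl ethers at high temperature.

18 is cut at C5–C10 to give 17 and an isopropenyl organometallic reagent. The gain is an aldehyde whose only new stereocentre (C5) is lost again in the next step. The demand is addition without epimerisation of C6.

17 is cut at C6–C7 to give 15 and formaldehyde. This is where C6 is set by a catalyst and where the racemic bicycle is resolved, because the two enantiomers of 15 become separable diastereomers. The demand is catalyst control that overrides the weak bias of the quaternary C8.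

15 is traced back through 14 to 12 by changing the oxidation level of C5: the aldehyde comes from a vinyl group on C8. The gain is a substituent that is inert through the early steps. The demand is hydroboration of the vinyl group in the presence of the ring alkene.

12 is cut at C16–C17 (and at O16–Si) to give 10. The demand is methyl delivery to the exo face of the C16 ketone, which places the hydroxyl where the target has it.

10 is traced back to 7 by replacing the C9=C11 alkene with a C9–Cl bond and a C11 carbonyl, and the C16 ketone with its silyl enol ether. The chlorine that the cycloaddition leaves behind then marks where the alkene must go. The demand is that the chlorine sits on C9 and not on C12.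

7 is cut at C8–C9 and C12–C13 to give 5 and 6. The gain is the whole bicyclo[3.2.1]octane, with the quaternary bridgehead, in one step from an achiral diene. The demand is regioselective union of the polarised diene with the unsymmetrical cation.

5 is traced back through 4 and 2 to 1 by removing the silyl group and cutting the C6–C8 bond between the vinyl group and the ring. The gain is a commercial dione. The demand is 1,2-addition to the vinylogous ester and enolisation of 4 on the ring side.

## Other disconnections considered

Alternative 1: The cut is C8–C15 together with the C16–O bond. Ring D of the diacetate methyl ester A2 becomes an isopropenyl group on C13 of the tricyclic C8=C14 alkene A1. Forward, aqueous acid would protonate C14, the tertiary C8 cation would be trapped by the terminal carbon of the isopropenyl group, and water would end the sequence at C16.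
- In its favour: it mirrors the way such bicyclooctanes are thought to arise in nature, and it needs no organometallic reagent and no protection of O16. C8 can only form cis to C13, so the bridgehead configuration is as secure as in the chosen plan; on that point the two are equal. On the directness of carbinol installation the alternative is the better.
- Against it here: the C8 cation has other exits (loss of H9 to the tetrasubstituted alkene, hydride and alkyl shifts). Nothing in A1 steers water to the endo face of C16. Capture on the open exo face, on the side of C14, would give the C16 epimer of A2, whereas methyl addition to a C16 ketone (step 6) puts the methyl on that open face and the hydroxyl where the target has it.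
- Comparison: the step adds one ring, one C–C bond and two stereocentres (C8, C16) to a precursor that already holds rings A–C, seven stereocentres and both quaternary carbons C4 and C10. The hard part is postponed, not solved. The chosen key step forms two rings, two C–C bonds and four stereocentres. The end game from A2 would be short, but the way to A1 would be longer than the twelve steps that lead to 24.

Alternative 2: The cut is the C11–C12 bond. Ring C of A4 is opened to the seven-membered cyclic sulfone A3, in which sulfur links C11 and C12. Forward, base and a halogen source would halogenate a carbon next to sulfur, 1,3-elimination would give the episulfone, and loss of SO2 would leave the C11=C12 alkene (Ramberg–Bäcklund reaction).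
- In its favour: the reaction is dependable for cis-cycloalkenes, it does not matter which α-carbon is halogenated, and no stereocentre is at stake. In reliability of the bond-forming event it is the better of the two. It ends at the same C11=C12 alkene as step 13, so the final hydrogenation would be shared; there the two are equal.
- Against it here: the bond made is the least demanding one of the skeleton. All nine stereocentres and rings A, B and D must already be present in A3, and two carbon–sulfur bonds are built only to be destroyed. Strong base meets a methyl ester and a free tertiary alcohol. The methoxymethyl ethers and the axial methyl ester of A4 would later need acidic and strongly nucleophilic cleavage next to the tertiary carbinol and the β-hydroxy ester.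
- Comparison: the alternative spends its key step on one bond and no stereocentre, against two rings and four stereocentres in the chosen plan.

Alternative 3: The cut is C8–C9 and C12–C13. Rings B and C of A6 are opened to the chloromethyl ketone A5, in which ring A carries the three-carbon ketone unit on C10 and a 2-silyloxycyclopentadiene on C6. Forward, base in trifluoroethanol would turn the chloromethyl ketone into the C9–C11–C12 oxyallyl cation, which would add across C8 and C13 of the tethered diene.
- In its favour: two rings, two C–C bonds and three stereocentres (C8, C9, C13) arise at once, and the C11 ketone and C16 enol ether come out differentiated. The three-atom tether fixes the regiochemistry; on that point it is the better of the two, because the intermolecular cycloaddition of step 4 must rely on the polarity of the diene. In rings and bonds formed it is the equal of step 13.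
- Against it here: the sense of C8 and C9 relative to C10, C5 and C6 depends on which diene face and tether conformation react, and no element of A5 decides this clearly. The silyloxydiene can isomerise by 1,5-hydrogen shifts. A5 is a cyclohexane with four contiguous stereocentres, two of them quaternary, and is harder to make than 24. Afterwards the C11 carbonyl must be removed and C16 methylated in the presence of the C19 ester.
- Comparison: the chosen plan uses the same cycloaddition type early, on achiral material, and leaves the crowded C4/C10 region to the radical step, which sets four stereocentres instead of three and needs no deoxygenation.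

Key step: step 13

Remark on the chemistry (assumptions):
- The (4+3) cycloaddition is not enantioselective. Compounds 7–15 are racemic and their SMILES show the enantiomer that is carried on. 16 is the pair of (6S) diastereomers. From 17 on every compound is a single enantiomer.
- Carbon numbers C1–C20 are those of the gibberellane skeleton, also in the early intermediates.
- Bco stands for the 6-exo-methyl-6-endo-(triethylsilyloxy)bicyclo[3.2.1]oct-2-en-1-yl group with the configuration of 12 (its C1 is C8, exo means syn to the one-carbon bridge C14).

## Steps

Step 1
Reactants: 1 cyclopentane-1,3-dione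
Product: 2 3-ethoxycyclopent-2-en-1-one
Conditions: EtOH, cat. TsOH, toluene, reflux, Dean–Stark
Reagents that add atoms: ethanol, CCO
Why: Acid-catalysed condensation of the enolised 1,3-dione with ethanol under removal of water gives the vinylogous ester (enol etherification of a 1,3-diketone). No stereocentre is formed.

Step 2
Reactants: 2 3-ethoxycyclopent-2-en-1-one
Product: 4 3-ethenylcyclopent-2-en-1-one, via bromomagnesium 1-ethenyl-3-ethoxycyclopent-2-en-1-olate 3 (not isolated)
Conditions: CH2=CHMgBr, THF, −78 → 0 °C; then 1 M HCl, 0 °C
Reagents that add atoms: vinylmagnesium bromide, C=C[Mg]Br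
Why: 1,2-Addition to the vinylogous ester and acid-induced loss of ethanol from the tertiary allylic alcohol transpose the carbonyl (Stork–Danheiser sequence). The ring carbon that receives the vinyl group becomes C8 and the vinyl carbons become C6 and C5.

Step 3
Reactants: 4 3-ethenylcyclopent-2-en-1-one
Product: 5 tert-butyl[(4-ethenylcyclopenta-1,4-dien-1-yl)oxy]dimethylsilane
Conditions: TBSOTf, Et3N, Et2O, −78 → 0 °C; used cold and at once
Reagents that add atoms: tert-butyldimethylsilyl trifluoromethanesulfonate, CC(C)(C)[Si](C)(C)OS(=O)(=O)C(F)(F)F
Why: O-Silylation of the enone and deprotonation at the α' carbon (soft enolisation) should give the cross-conjugated 2-silyloxydiene. The triene is not stored, because silyloxycyclopentadienes undergo 1,5-hydrogen shifts and dimerise.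

Step 4
Reactants: 5 tert-butyl[(4-ethenylcyclopenta-1,4-dien-1-yl)oxy]dimethylsilane; 6 1,3-dichloropropan-2-one
Product: 7 rac-6-(tert-butyldimethylsilyloxy)-2-chloro-1-ethenylbicyclo[3.2.1]oct-6-en-3-one (C2 epimers; bridgeheads as in 10)
Conditions: Et3N, CF3CH2OH, 0 °C, slow addition of 6
Reagents that add atoms: none
Why: Amine-induced loss of HCl from 6 in ionising trifluoroethanol generates the chloro-substituted oxyallyl cation, which adds across the diene termini ((4+3) cycloaddition of an oxyallyl cation to a cyclopentadiene) and forms C12–C13, C8–C9 and both bridgeheads as a racemate. The enol-ether carbon C13 is the nucleophilic terminus and should bond first to the unhindered CH2 end of the cation, so that chlorine ends on C9 next to the quaternary C8. The configuration at C9 is irrelevant because it is destroyed in step 5.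

Step 5
Reactants: 7 rac-6-(tert-butyldimethylsilyloxy)-2-chloro-1-ethenylbicyclo[3.2.1]oct-6-en-3-one
Product: 10 rac-1-ethenylbicyclo[3.2.1]oct-2-en-6-one (drawn enantiomer 1S,5R), via chlorohydrin aluminate 8 (not isolated), via silyl enol ether diene 9 (not isolated)
Conditions: LiAlH4, THF, −78 °C; Li powder, −78 °C → rt; then 1 M HCl, THF, rt
Reagents that add atoms: none
Why: Hydride reduction gives the β-chloro alkoxide, and reductive lithiation of the C–Cl bond followed by loss of the neighbouring oxide puts the alkene between C9 and C11 whatever the chlorohydrin configuration (Boord-type reductive β-elimination). The acidic work-up hydrolyses the silyl enol ether to the C16 ketone. Isolated alkenes and the enol ether should be inert to lithium at low temperature.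

Step 6
Reactants: 10 rac-1-ethenylbicyclo[3.2.1]oct-2-en-6-one
Product: 12 rac-[(1-ethenyl-6-methylbicyclo[3.2.1]oct-2-en-6-yl)oxy]triethylsilane (drawn enantiomer 1S,5R,6S; methyl exo), via tertiary alkoxide 11 (not isolated)
Conditions: MeLi, CeCl3, THF, −78 °C; then TESOTf, −78 → 0 °C
Reagents that add atoms: methyllithium, [Li]C; triethylsilyl trifluoromethanesulfonate, CC[Si](CC)(CC)OS(=O)(=O)C(F)(F)F
Why: The organocerium reagent adds to the enolisable ketone without deprotonation and from the exo face, which is flanked only by one hydrogen of C14 (1,2-addition under steric approach control in a bicyclo[3.2.1]octan-6-one). This sets C16 with methyl exo and oxygen endo, as in the target. The alkoxide is silylated in the same flask because a free O16 would be a liability in steps 11 and 13.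

Step 7
Reactants: 12 rac-[(1-ethenyl-6-methylbicyclo[3.2.1]oct-2-en-6-yl)oxy]triethylsilane
Product: 14 rac-2-Bco-ethan-1-ol, via B-alkyl-9-borabicyclononane 13 (not isolated)
Conditions: 9-BBN, THF, 0 °C → rt; then NaOH, H2O2, 0 °C
Reagents that add atoms: hydrogen peroxide, OO; 9-borabicyclo[3.3.1]nonane, B1C2CCCC1CCC2 (its boron stays only in 13)
Why: 9-BBN hydroborates the monosubstituted vinyl group anti-Markovnikov far faster than the hindered cis-disubstituted ring alkene, and oxidation with retention gives the primary alcohol (hydroboration–oxidation). No stereocentre changes.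

Step 8
Reactants: 14 rac-2-Bco-ethan-1-ol
Product: 15 rac-2-Bco-acetaldehyde
Conditions: Dess–Martin periodinane, NaHCO3, CH2Cl2, 0 °C → rt
Reagents that add atoms: none
Why: Buffered Dess–Martin oxidation converts the primary alcohol into the aldehyde without touching the tertiary silyl ether or the alkene. The aldehyde has no α-stereocentre and a quaternary β-carbon, so it should be stable.

Step 9
Reactants: 15 rac-2-Bco-acetaldehyde
Product: 17 (2S)-3-(tert-butyldiphenylsilyloxy)-2-Bco-propanal (single enantiomer after chromatography), via (2S)-3-hydroxy-2-Bco-propanal 16 (not isolated)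
Conditions: aq. HCHO, (R)-2-[diphenyl(trimethylsilyloxy)methyl]pyrrolidine (20 mol %), toluene, pH 7 buffer, rt; then TBDPSCl, imidazole, CH2Cl2, 0 °C; chromatography
Reagents that add atoms: formaldehyde, C=O; tert-butyl(chloro)diphenylsilane, CC(C)(C)[Si](Cl)(c1ccccc1)c1ccccc1
Why: Formaldehyde attacks the E-enamine of 15 on the face remote from the diphenyl(silyloxy)methyl group (organocatalytic enantioselective α-hydroxymethylation of an aldehyde), which with the (R)-catalyst should give (S)-configured C6 in both enantiomers of 15, the bicycle exerting little bias of its own. The two enantiomers of 15 thus become two diastereomers, and chromatography of their silyl ethers should deliver 17 as a single enantiomer. Immediate silylation protects the dehydration-prone aldol 16.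

Step 10
Reactants: 17 (2S)-3-(tert-butyldiphenylsilyloxy)-2-Bco-propanal
Product: 18 (2S)-1-(tert-butyldiphenylsilyloxy)-4-methyl-2-Bco-pent-4-en-3-ol (C3 epimers)
Conditions: CH2=C(CH3)MgBr, THF, −78 → 0 °C
Reagents that add atoms: isopropenylmagnesium bromide, CC(=C)[Mg]Br
Why: Grignard 1,2-addition to the aldehyde forms C5–C10 at low temperature, where the hindered α-hydrogen at C6 should not be removed. Both carbinol epimers are carried on because C5 becomes sp2 in step 11.

Step 11
Reactants: 18 (2S)-1-(tert-butyldiphenylsilyloxy)-4-methyl-2-Bco-pent-4-en-3-ol; 19 1,1,1-triethoxyethane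
Product: 21 ethyl (4E,6S)-7-(tert-butyldiphenylsilyloxy)-4-methyl-6-Bco-hept-4-enoate, via mixed ketene acetal 20 (not isolated)
Conditions: 19 (excess), cat. EtCO2H, 135 °C, distilling off EtOH
Reagents that add atoms: none
Why: Exchange with the orthoester and loss of ethanol give the ketene acetal, whose chair [3,3]-sigmatropic shift (Johnson–Claisen rearrangement) forms C1–C2 and moves the alkene to C5=C10. The bulky C6 substituent is equatorial in the chair, which sets the E geometry; C6 itself is untouched.

Step 12
Reactants: 21 ethyl (4E,6S)-7-(tert-butyldiphenylsilyloxy)-4-methyl-6-Bco-hept-4-enoate; 22 benzyl propanoate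
Product: 24 benzyl (6E,8S)-9-(tert-butyldiphenylsilyloxy)-2,6-dimethyl-3-oxo-8-Bco-non-6-enoate (C2 epimers), via lithium enolate of benzyl propanoate 23 (not isolated)
Conditions: 22 (3 equiv), LiN(i-Pr)2 (3 equiv), THF, −78 °C; then 21, −78 → −20 °C; aq. NH4Cl
Reagents that add atoms: lithium diisopropylamide, [Li]N(C(C)C)C(C)C (its lithium stays only in 23)
Why: The preformed enolate of 22, used in excess, is acylated by 21 at C3 (crossed Claisen condensation), and deprotonation of the β-keto ester drives the reaction. The benzyl ester is chosen so that C19 can later be freed by hydrogenolysis. C4 forms as a mixture, which does not matter because it becomes a radical centre.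

Step 13
Reactants: 24 benzyl (6E,8S)-9-(tert-butyldiphenylsilyloxy)-2,6-dimethyl-3-oxo-8-Bco-non-6-enoate
Product: 25 benzyl 7-(tert-butyldiphenylsilyloxy)-3-oxo-16-(triethylsilyloxy)gibberell-11-en-19-oate (H5 and H9 and C7 on one face; C19 and C20 on the other)
Conditions: Mn(OAc)3·2H2O (2.2 equiv), Cu(OAc)2·H2O (0.2 equiv), NaOAc, degassed AcOH, 0.01 M, rt
Reagents that add atoms: none
Why: Mn(OAc)3 converts the α-methyl β-keto ester into its manganese enolate and, by inner-sphere electron transfer, into the electrophilic C4 radical; the closest known reaction type is the Mn(OAc)3/Cu(OAc)2 oxidative polycyclisation of unsaturated α-methyl β-keto esters. Ring A closes 6-endo-trig: the radical adds to C5, the less substituted end of the trisubstituted alkene, through a chair with the C6 branch equatorial, and leaves the tertiary C10 radical. Ring B closes 5-exo-trig by attack of C10 on C9 of the bicyclooctene; the secondary C11 radical is then captured by Cu(OAc)2 and loses a hydrogen from C12 to give the C11=C12 alkene, the monovalent copper being re-oxidised by Mn(OAc)3. C4 is set by the chair, in which the ester is axial and therefore cis to C20, as is usual for this radical class. C5 is set by allylic 1,3-strain: H6 lies in the alkene plane next to C20 and C4 enters on the face opposite the bulky bicyclooctenyl group, which puts H5 trans to H6. C9 is set by the tether, since C6 on the bridgehead C8 lets C10 reach only the alkene face syn to C14, and C10 is expected to form the new bond equatorially with C20 axial (trans A/B), as in radical polyene cyclisations that end with a 5-exo closure. The step needs cyclisation of the C10 radical to outrun its oxidation, which a low concentration of Cu(OAc)2 and high dilution should secure, and it needs the C11 intermediate to escape capture by O16, which the triethylsilyl ether secures.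

Step 14
Reactants: 25 benzyl 7-(tert-butyldiphenylsilyloxy)-3-oxo-16-(triethylsilyloxy)gibberell-11-en-19-oate
Product: 26 benzyl 7-(tert-butyldiphenylsilyloxy)-3β-hydroxy-16-(triethylsilyloxy)gibberell-11-en-19-oate (3-OH axial)
Conditions: K[(s-Bu)3BH], THF, −78 °C; aq. NH4Cl
Reagents that add atoms: none
Why: The bulky trialkylborohydride attacks the C3 ketone along the equatorial direction, avoiding the syn-axial hydrogens at C1 and C5, and should give the axial alcohol cis to C18 (steric approach control). The keto ester has no α-hydrogen and cannot epimerise, and reduction before ester cleavage avoids a decarboxylation-prone 3-oxo acid.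

Step 15
Reactants: 26 benzyl 7-(tert-butyldiphenylsilyloxy)-3β-hydroxy-16-(triethylsilyloxy)gibberell-11-en-19-oate
Product: 27 benzyl 3β,7,16-trihydroxygibberell-11-en-19-oate
Conditions: Bu4NF, AcOH (1:1), THF, rt
Reagents that add atoms: none
Why: Fluoride cleaves both silicon–oxygen bonds (desilylation). Buffering with acetic acid keeps the medium non-basic, so the β-hydroxy ester should not undergo retro-aldol cleavage and the hindered benzyl ester should stay intact.

Step 16
Reactants: 27 benzyl 3β,7,16-trihydroxygibberell-11-en-19-oate
Product: 28 3β,7,16-trihydroxygibberellan-19-oic acid (CNP0170663.1)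
Conditions: H2 (1 atm), Pd/C (10% palladium on carbon), EtOAc–MeOH, rt
Reagents that add atoms: none
Why: Heterogeneous hydrogenation saturates the cis-disubstituted C11=C12 alkene, which creates no stereocentre, and hydrogenolyses the benzyl ester in the same operation. The acid is thus released under neutral conditions, and the product is isolated by filtration.

## Compound list

1 | cyclopentane-1,3-dione | O=C1CCC(=O)C1 | starting material
2 | 3-ethoxycyclopent-2-en-1-one | CCOC1=CC(=O)CC1 | intermediate
3 | bromomagnesium 1-ethenyl-3-ethoxycyclopent-2-en-1-olate (racemic, shown as the alcohol, not isolated) | C=CC1(O)C=C(OCC)CC1 | intermediate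
4 | 3-ethenylcyclopent-2-en-1-one | C=CC1=CC(=O)CC1 | intermediate
5 | tert-butyl[(4-ethenylcyclopenta-1,4-dien-1-yl)oxy]dimethylsilane | C=CC1=CC(O[Si](C)(C)C(C)(C)C)=CC1 | intermediate
6 | 1,3-dichloropropan-2-one | O=C(CCl)CCl | starting material
7 | rac-6-(tert-butyldimethylsilyloxy)-2-chloro-1-ethenylbicyclo[3.2.1]oct-6-en-3-one (C2 epimers) | C=C[C@@]13C[C@@H](CC(=O)C1Cl)C(O[Si](C)(C)C(C)(C)C)=C3 | intermediate
8 | rac-6-(tert-butyldimethylsilyloxy)-2-chloro-1-ethenylbicyclo[3.2.1]oct-6-en-3-ol (as aluminate, not isolated) | C=C[C@@]13C[C@@H](CC(O)C1Cl)C(O[Si](C)(C)C(C)(C)C)=C3 | intermediate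
9 | rac-tert-butyl[(1-ethenylbicyclo[3.2.1]octa-2,6-dien-6-yl)oxy]dimethylsilane (not isolated) | C=C[C@@]13C[C@@H](CC=C1)C(O[Si](C)(C)C(C)(C)C)=C3 | intermediate
10 | rac-1-ethenylbicyclo[3.2.1]oct-2-en-6-one (drawn 1S,5R) | C=C[C@@]13C[C@@H](CC=C1)C(=O)C3 | intermediate
11 | rac-1-ethenyl-6-methylbicyclo[3.2.1]oct-2-en-6-ol (drawn 1S,5R,6S; as alkoxide, not isolated) | C=C[C@@]13C[C@@H](CC=C1)[C@@](C)(O)C3 | intermediate
12 | rac-[(1-ethenyl-6-methylbicyclo[3.2.1]oct-2-en-6-yl)oxy]triethylsilane (drawn 1S,5R,6S; methyl exo) | C=C[C@@]13C[C@@H](CC=C1)[C@@](C)(O[Si](CC)(CC)CC)C3 | intermediate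
13 | rac-9-(2-Bco-ethyl)-9-borabicyclo[3.3.1]nonane (not isolated) | C1CCC2CCCC1B2CC[C@@]34C[C@@H](CC=C3)[C@@](C)(O[Si](CC)(CC)CC)C4 | intermediate
14 | rac-2-Bco-ethan-1-ol | OCC[C@@]13C[C@@H](CC=C1)[C@@](C)(O[Si](CC)(CC)CC)C3 | intermediate
15 | rac-2-Bco-acetaldehyde | O=CC[C@@]13C[C@@H](CC=C1)[C@@](C)(O[Si](CC)(CC)CC)C3 | intermediate
16 | (2S)-3-hydroxy-2-Bco-propanal (not isolated; drawn with the bicycle that is carried on) | O=C[C@H](CO)[C@@]13C[C@@H](CC=C1)[C@@](C)(O[Si](CC)(CC)CC)C3 | intermediate
17 | (2S)-3-(tert-butyldiphenylsilyloxy)-2-Bco-propanal | O=C[C@H](CO[Si](c4ccccc4)(c5ccccc5)C(C)(C)C)[C@@]13C[C@@H](CC=C1)[C@@](C)(O[Si](CC)(CC)CC)C3 | intermediate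
18 | (2S)-1-(tert-butyldiphenylsilyloxy)-4-methyl-2-Bco-pent-4-en-3-ol (C3 epimers) | C=C(C)C(O)[C@H](CO[Si](c4ccccc4)(c5ccccc5)C(C)(C)C)[C@@]13C[C@@H](CC=C1)[C@@](C)(O[Si](CC)(CC)CC)C3 | intermediate
19 | 1,1,1-triethoxyethane (triethyl orthoacetate) | CC(OCC)(OCC)OCC | starting material
20 | 1-ethoxyethenyl ether of 18 (mixed ketene acetal, not isolated) | C=C(OCC)OC(C(C)=C)[C@H](CO[Si](c4ccccc4)(c5ccccc5)C(C)(C)C)[C@@]13C[C@@H](CC=C1)[C@@](C)(O[Si](CC)(CC)CC)C3 | intermediate
21 | ethyl (4E,6S)-7-(tert-butyldiphenylsilyloxy)-4-methyl-6-Bco-hept-4-enoate | CCOC(=O)CC/C(C)=C/[C@H](CO[Si](c4ccccc4)(c5ccccc5)C(C)(C)C)[C@@]13C[C@@H](CC=C1)[C@@](C)(O[Si](CC)(CC)CC)C3 | intermediate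
22 | benzyl propanoate | CCC(=O)OCc1ccccc1 | starting material
23 | lithium enolate of benzyl propanoate (not isolated) | CC=C(O[Li])OCc1ccccc1 | intermediate
24 | benzyl (6E,8S)-9-(tert-butyldiphenylsilyloxy)-2,6-dimethyl-3-oxo-8-Bco-non-6-enoate (C2 epimers) | O=C(OCc6ccccc6)C(C)C(=O)CC/C(C)=C/[C@H](CO[Si](c4ccccc4)(c5ccccc5)C(C)(C)C)[C@@]13C[C@@H](CC=C1)[C@@](C)(O[Si](CC)(CC)CC)C3 | intermediate
25 | benzyl 7-(tert-butyldiphenylsilyloxy)-3-oxo-16-(triethylsilyloxy)gibberell-11-en-19-oate | C[C@@]12CCC(=O)[C@@](C)(C(=O)OCc6ccccc6)[C@H]1[C@H](CO[Si](c4ccccc4)(c5ccccc5)C(C)(C)C)[C@@]13C[C@@H](C=C[C@@H]21)[C@@](C)(O[Si](CC)(CC)CC)C3 | intermediate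
26 | benzyl 7-(tert-butyldiphenylsilyloxy)-3β-hydroxy-16-(triethylsilyloxy)gibberell-11-en-19-oate | C[C@@]12CC[C@H](O)[C@@](C)(C(=O)OCc6ccccc6)[C@H]1[C@H](CO[Si](c4ccccc4)(c5ccccc5)C(C)(C)C)[C@@]13C[C@@H](C=C[C@@H]21)[C@@](C)(O[Si](CC)(CC)CC)C3 | intermediate
27 | benzyl 3β,7,16-trihydroxygibberell-11-en-19-oate | C[C@@]12CC[C@H](O)[C@@](C)(C(=O)OCc6ccccc6)[C@H]1[C@H](CO)[C@@]13C[C@@H](C=C[C@@H]21)[C@@](C)(O)C3 | intermediate
28 | 3β,7,16-trihydroxygibberellan-19-oic acid, CNP0170663.1 (3-OH axial and cis to C18; 16-methyl syn to C14) | C[C@@]12CC[C@H](O)[C@@](C)(C(=O)O)[C@H]1[C@H](CO)[C@@]13C[C@@H](CC[C@@H]21)[C@@](C)(O)C3 | target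

## Step count and least certain steps

Total step count: 16. Longest linear sequence: 16 steps (1 → 28; 6, 19 and 22 are purchased).

Step 13 (key step). The most likely failure is oxidation of the tertiary C10 radical, by Cu(OAc)2 or Mn(OAc)3, to a ring A alkene or acetate before ring B closes, because the 5-exo attack on C9 is slowed by the neighbouring quaternary C8. Further risks are bond formation at C10 on the wrong face (cis A/B junction) and loss of H9 instead of H12 in the copper step. The fallback sets out from 24 and comes back at 28. Bromination of 24 (NBS, cat. Mg(ClO4)2, EtOAc) would give benzyl (6E,8S)-2-bromo-9-(tert-butyldiphenylsilyloxy)-2,6-dimethyl-3-oxo-8-Bco-non-6-enoate F1. Slow addition of Bu3SnH and AIBN in refluxing benzene would run the same two ring closures as a reductive tin-hydride chain, in which no oxidant competes for the C10 radical and the C11 radical is quenched by hydrogen transfer, giving the saturated tetracyclic ketone F2. K[(s-Bu)3BH] would then give the saturated 3β-alcohol F3, Bu4NF/AcOH the saturated triol benzyl ester F4, and hydrogenolysis (H2, Pd/C) 28. This path also removes any risk of alkene migration in the last step.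

Step 4. The most likely failures are loss of the silyl group from the intermediate silyloxyallyl cation before the second bond forms (open-chain alkylation instead of cycloaddition), isomerisation or dimerisation of 5, and bonding of the chlorine-bearing end of the cation to C13, which would put chlorine on C12 and the alkene of step 5 at C11=C12. The fallback sets out from 4 and comes back at 10. Deprotonation of 4 at C13 with LiN(i-Pr)2 and alkylation with commercial 1,3-dibromopropene would give 5-[(Z)-3-bromoprop-2-enyl]-3-ethenylcyclopent-2-en-1-one F5. Bu3SnH and AIBN would generate the vinyl radical at C9, whose geometrical isomers interconvert, and its 6-exo conjugate addition to C8 of the enone would give 10 with the alkene fixed at C9=C11 by construction.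

Step 9. The most likely failures are slow enamine formation from the neopentyl-type aldehyde, dehydration of 16 to the α-methylene aldehyde, incomplete catalyst control in the mismatched enantiomer, and poor separation of the diastereomeric silyl ethers. The fallback sets out from 15 and comes back at 18. NaClO2 oxidation would give rac-2-Bco-acetic acid F6, and DCC/DMAP coupling with (R)-4-benzyloxazolidin-2-one the N-acyl oxazolidinone F7. An Evans aldol reaction (Bu2BOTf, i-Pr2NEt, then methacrolein) would give the syn-aldol F8, in which the auxiliary fixes C6 and the diastereomers from the two bridgehead series are separated. LiBH4 would release (2S)-4-methyl-2-Bco-pent-4-ene-1,3-diol F9, and TBDPSCl/imidazole would silylate its primary hydroxyl to give 18 as a single C3 epimer.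

Step 12. The most likely failures are proton exchange between 23 and 21 followed by self-condensation, and sluggish attack of the α-substituted enolate on an unactivated ethyl ester, with decomposition of 23 on warming. The fallback sets out from 21 and comes back at 24. LiOH hydrolysis would give (4E,6S)-7-(tert-butyldiphenylsilyloxy)-4-methyl-6-Bco-hept-4-enoic acid F10, and Im2CO its acyl imidazole F11. Addition of F11 to 23 (two equivalents, THF, −78 °C) would give 24 by acylation with an activated acyl donor that reacts at low temperature.

## Further compounds

F1 | step 13 | benzyl (6E,8S)-2-bromo-9-(tert-butyldiphenylsilyloxy)-2,6-dimethyl-3-oxo-8-Bco-non-6-enoate | O=C(OCc6ccccc6)C(C)(Br)C(=O)CC/C(C)=C/[C@H](CO[Si](c4ccccc4)(c5ccccc5)C(C)(C)C)[C@@]13C[C@@H](CC=C1)[C@@](C)(O[Si](CC)(CC)CC)C3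
F2 | step 13 | benzyl 7-(tert-butyldiphenylsilyloxy)-3-oxo-16-(triethylsilyloxy)gibberellan-19-oate (11,12-dihydro-25) | C[C@@]12CCC(=O)[C@@](C)(C(=O)OCc6ccccc6)[C@H]1[C@H](CO[Si](c4ccccc4)(c5ccccc5)C(C)(C)C)[C@@]13C[C@@H](CC[C@@H]21)[C@@](C)(O[Si](CC)(CC)CC)C3
F3 | step 13 | benzyl 7-(tert-butyldiphenylsilyloxy)-3β-hydroxy-16-(triethylsilyloxy)gibberellan-19-oate (11,12-dihydro-26) | C[C@@]12CC[C@H](O)[C@@](C)(C(=O)OCc6ccccc6)[C@H]1[C@H](CO[Si](c4ccccc4)(c5ccccc5)C(C)(C)C)[C@@]13C[C@@H](CC[C@@H]21)[C@@](C)(O[Si](CC)(CC)CC)C3
F4 | step 13 | benzyl 3β,7,16-trihydroxygibberellan-19-oate (11,12-dihydro-27) | C[C@@]12CC[C@H](O)[C@@](C)(C(=O)OCc6ccccc6)[C@H]1[C@H](CO)[C@@]13C[C@@H](CC[C@@H]21)[C@@](C)(O)C3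
F5 | step 4 | 5-[(Z)-3-bromoprop-2-enyl]-3-ethenylcyclopent-2-en-1-one (racemic; enantiomer leading to drawn 10) | C=CC1=CC(=O)[C@H](C/C=C\Br)C1
F6 | step 9 | rac-2-Bco-acetic acid | OC(=O)C[C@@]13C[C@@H](CC=C1)[C@@](C)(O[Si](CC)(CC)CC)C3
F7 | step 9 | (4R)-4-benzyl-3-(2-Bco-acetyl)oxazolidin-2-one | O=C(C[C@@]13C[C@@H](CC=C1)[C@@](C)(O[Si](CC)(CC)CC)C3)N4[C@H](Cc5ccccc5)COC4=O
F8 | step 9 | (4R)-4-benzyl-3-(3-hydroxy-4-methyl-2-Bco-pent-4-enoyl)oxazolidin-2-one (syn-aldol) | C=C(C)[C@H](O)[C@H](C(=O)N4[C@H](Cc5ccccc5)COC4=O)[C@@]13C[C@@H](CC=C1)[C@@](C)(O[Si](CC)(CC)CC)C3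
F9 | step 9 | (2S)-4-methyl-2-Bco-pent-4-ene-1,3-diol | C=C(C)[C@H](O)[C@H](CO)[C@@]13C[C@@H](CC=C1)[C@@](C)(O[Si](CC)(CC)CC)C3
F10 | step 12 | (4E,6S)-7-(tert-butyldiphenylsilyloxy)-4-methyl-6-Bco-hept-4-enoic acid | OC(=O)CC/C(C)=C/[C@H](CO[Si](c4ccccc4)(c5ccccc5)C(C)(C)C)[C@@]13C[C@@H](CC=C1)[C@@](C)(O[Si](CC)(CC)CC)C3
F11 | step 12 | 1-[(4E,6S)-7-(tert-butyldiphenylsilyloxy)-4-methyl-6-Bco-hept-4-enoyl]imidazole | O=C(CC/C(C)=C/[C@H](CO[Si](c4ccccc4)(c5ccccc5)C(C)(C)C)[C@@]13C[C@@H](CC=C1)[C@@](C)(O[Si](CC)(CC)CC)C3)n7ccnc7
A1 | alternative 1 | tricyclic C8=C14 alkene with a C13 isopropenyl group (3,7-diacetate, methyl ester) | C[C@@]12CC[C@H](OC(C)=O)[C@@](C)(C(=O)OC)[C@H]1[C@H](COC(C)=O)C3=C[C@@H](CC[C@@H]23)C(C)=C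
A2 | alternative 1 | tetracyclic 16-carbinol as 3,7-diacetate methyl ester | C[C@@]12CC[C@H](OC(C)=O)[C@@](C)(C(=O)OC)[C@H]1[C@H](COC(C)=O)[C@@]13C[C@@H](CC[C@@H]21)[C@@](C)(O)C3
A3 | alternative 2 | cyclic sulfone with sulfur between C11 and C12 (3,7-bis-methoxymethyl ether, methyl ester) | C[C@@]12CC[C@H](OCOC)[C@@](C)(C(=O)OC)[C@H]1[C@H](COCOC)[C@@]13C[C@@H](CS(=O)(=O)C[C@@H]21)[C@@](C)(O)C3
A4 | alternative 2 | tetracycle with C11=C12 alkene (3,7-bis-methoxymethyl ether, methyl ester) | C[C@@]12CC[C@H](OCOC)[C@@](C)(C(=O)OC)[C@H]1[C@H](COCOC)[C@@]13C[C@@H](C=C[C@@H]21)[C@@](C)(O)C3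
A5 | alternative 3 | ring A chloromethyl ketone tethered to a 2-silyloxycyclopentadiene | C[C@@]1(CC(=O)CCl)CC[C@H](OCOC)[C@@](C)(C(=O)OC)[C@H]1[C@H](COCOC)C1=CC(O[Si](C)(C)C(C)(C)C)=CC1
A6 | alternative 3 | tetracyclic C11 ketone with C16 silyl enol ether | C[C@@]12CC[C@H](OCOC)[C@@](C)(C(=O)OC)[C@H]1[C@H](COCOC)[C@@]13C[C@@H](CC(=O)[C@@H]21)C(O[Si](C)(C)C(C)(C)C)=C3
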